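**Retrosynthetic overview**

- Locants: trione ring A is C1–C6 (C1 spiro); the hydrindane is C1'–C7a' (C5' = C1).
- Target ⇐ acyclic 13 in one flask: C3a'–C7a' by attack of the C3a' ketone enolate on a (2R,3R)-epoxide (closes the cyclohexane), then C2'–C3' by SmI2 Barbier addition of the C2' chloride to the C3' methyl ketone (closes the cyclopentane).
- 13 ⇐ catalytic asymmetric Michael addition of 11 to methyl vinyl ketone; 11 ⇐ reductive Knoevenagel alkylation of diprenyl trione 6 with epoxy aldehyde 10.
- 6 ⇐ methyl 2,4,6-trihydroxybenzoate (ester as removable blocking group: acylation, gem-diprenylation, decarboxylation); 10 ⇐ 5-chloro-2-methylpent-2-ene (allylic oxidation, Sharpless epoxidation, oxidation).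
- Enabling feature: the syn-1,4-diol array O–C7'–C7a'–C3a'–C3'–O. C3a' is α to a latent methyl ketone (C3'), C7a' is the distal carbon of a latent C7'/C7a' epoxide, and the C1'–C2' bridge on C7a' reaches C3'. Ring order: A, then cyclohexane, then cyclopentane.

Key step: step 9

Remark: the trione ring is written throughout in the enol tautomer of the target SMILES; compound 11 is an epimerisable mixture at C2 until step 8 fixes that carbon.

Step 1
Reactants: 1 methyl 2,4,6-trihydroxybenzoate; 2 3-methylbutanoyl chloride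
Product: 3 methyl 2,4,6-trihydroxy-3-(3-methylbutanoyl)benzoate
Conditions: AlCl3 (3 equiv), PhNO2–CH2Cl2, 0 °C to rt; aq. HCl
Reagents that add atoms: none
Why: Friedel–Crafts C-acylation of the phloroglucinol ring at one of its two equivalent free positions, the ester blocking the carbon that later becomes the spiro centre; no stereocenter is formed.

Step 2
Reactants: 3 methyl 2,4,6-trihydroxy-3-(3-methylbutanoyl)benzoate; 4 1-bromo-3-methylbut-2-ene
Product: 5 methyl 2,4-dihydroxy-3-(3-methylbutanoyl)-5,5-bis(3-methylbut-2-en-1-yl)-6-oxocyclohexa-1,3-diene-1-carboxylate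
Conditions: NaOMe (3.2 equiv), MeOH, 0 °C; 4 (2.2 equiv), 0 °C to rt
Reagents that add atoms: none
Why: base-mediated dearomative C-alkylation of an acylphloroglucinol should place both prenyl groups on the only unsubstituted ring carbon, the second alkylation breaking aromaticity; no stereocenter is formed.

Step 3
Reactants: 5 methyl 2,4-dihydroxy-3-(3-methylbutanoyl)-5,5-bis(3-methylbut-2-en-1-yl)-6-oxocyclohexa-1,3-diene-1-carboxylate
Product: 6 5-hydroxy-4-(3-methylbutanoyl)-6,6-bis(3-methylbut-2-en-1-yl)cyclohex-4-ene-1,3-dione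
Conditions: NaOH (aq), MeOH, 50 °C; then 2 M HCl, rt
Reagents that add atoms: none
Why: saponification followed by decarboxylation of the vinylogous β-keto acid should free the ring CH2 between two carbonyls that becomes the spiro carbon; no stereocenter is formed.

Step 4
Reactants: 7 5-chloro-2-methylpent-2-ene
Product: 8 (E)-5-chloro-2-methylpent-2-en-1-ol
Conditions: SeO2 (10 mol %), t-BuOOH, CH2Cl2, rt
Reagents that add atoms: tert-butyl hydroperoxide, CC(C)(C)OO
Why: catalytic SeO2 allylic oxidation of a trisubstituted alkene should hydroxylate the methyl group trans to the chain, which fixes the E geometry needed for the epoxide.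

Step 5
Reactants: 8 (E)-5-chloro-2-methylpent-2-en-1-ol
Product: 9 [(2R,3R)-3-(2-chloroethyl)-2-methyloxiran-2-yl]methanol
Conditions: Ti(OiPr)4 (10 mol %), D-(−)-diethyl tartrate (12 mol %), t-BuOOH, 4 Å MS, CH2Cl2, −20 °C
Reagents that add atoms: tert-butyl hydroperoxide, CC(C)(C)OO
Why: Sharpless asymmetric epoxidation of an E-2-methyl allylic alcohol, in which the D-tartrate ligand should deliver oxygen to the face that gives the (2R,3R) epoxide, the source of C7' and C7a'.

Step 6
Reactants: 9 [(2R,3R)-3-(2-chloroethyl)-2-methyloxiran-2-yl]methanol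
Product: 10 (2S,3R)-3-(2-chloroethyl)-2-methyloxirane-2-carbaldehyde
Conditions: Dess–Martin periodinane, CH2Cl2, 0 °C to rt
Reagents that add atoms: none
Why: Dess–Martin oxidation of the primary alcohol; the α-carbon is quaternary, so the epoxide stereocenters cannot epimerise (the descriptor at C2 changes only by priority).

Step 7
Reactants: 6 5-hydroxy-4-(3-methylbutanoyl)-6,6-bis(3-methylbut-2-en-1-yl)cyclohex-4-ene-1,3-dione; 10 (2S,3R)-3-(2-chloroethyl)-2-methyloxirane-2-carbaldehyde
Product: 11 2-{[(2R,3R)-3-(2-chloroethyl)-2-methyloxiran-2-yl]methyl}-5-hydroxy-4-(3-methylbutanoyl)-6,6-bis(3-methylbut-2-en-1-yl)cyclohex-4-ene-1,3-dione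
Conditions: Hantzsch ester (1.1 equiv), L-proline (20 mol %), CH2Cl2, rt
Reagents that add atoms: none
Why: organocatalytic reductive Knoevenagel alkylation (condensation at the only CH2 of the trione, then hydride transfer to the alkylidene) should give clean mono-C-alkylation; the new ring carbon stays epimerisable and the epoxide centres are untouched.

Step 8
Reactants: 11 2-{[(2R,3R)-3-(2-chloroethyl)-2-methyloxiran-2-yl]methyl}-5-hydroxy-4-(3-methylbutanoyl)-6,6-bis(3-methylbut-2-en-1-yl)cyclohex-4-ene-1,3-dione; 12 but-3-en-2-one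
Product: 13 (1S)-1-{[(2R,3R)-3-(2-chloroethyl)-2-methyloxiran-2-yl]methyl}-4-hydroxy-3-(3-methylbutanoyl)-5,5-bis(3-methylbut-2-en-1-yl)-1-(3-oxobutyl)cyclohex-3-ene-2,6-dione
Conditions: 9-O-benzylcupreidine (10 mol %), 12 (1.5 equiv), CH2Cl2, −20 °C
Reagents that add atoms: none
Why: catalytic asymmetric Michael addition of a 2-substituted cyclic 1,3-dicarbonyl to an enone, in which the bifunctional cinchona base should select the enolate face on the strength of the different flanks (quaternary diprenyl carbon against planar acyl-enol carbon) and set the quaternary C1 as S; the pseudo-enantiomeric cupreine catalyst is used if the sense proves opposite.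

Step 9
Reactants: 13 (1S)-1-{[(2R,3R)-3-(2-chloroethyl)-2-methyloxiran-2-yl]methyl}-4-hydroxy-3-(3-methylbutanoyl)-5,5-bis(3-methylbut-2-en-1-yl)-1-(3-oxobutyl)cyclohex-3-ene-2,6-dione
Product: 15 (1S,3'R,3a'S,7'R,7a'R)-3',4,7'-trihydroxy-3',7'-dimethyl-3-(3-methylbutanoyl)-5,5-bis(3-methylbut-2-en-1-yl)-1',2',3',3a',4',6',7',7a'-octahydrospiro[cyclohex-3-ene-1,5'-indene]-2,6-dione, via chloro hydroxy ketone 14 (not isolated)
Conditions: LiN(SiMe3)2 (1.95 equiv), LiClO4 (1 equiv), THF, −78 to 0 °C; then AcOH (1 equiv), SmI2 (4 equiv), THF, visible light, rt; aq. NH4Cl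
Reagents that add atoms: none
Why: The first equivalent of LiN(SiMe3)2 turns ring A into its unreactive enolate and the second enolises the methyl ketone; after equilibration the internal C3a' enolate opens the epoxide at C7a' anti to oxygen to give 14, and after buffering with AcOH photo-excited SmI2 reduces the C2'–Cl bond to an alkylsamarium that adds to the C3' ketone. The two halves are the intramolecular alkylation of a ketone enolate by an epoxide and the SmI2 Barbier cyclisation of a halo ketone, here run in one flask. The cyclohexane ring closes 6-endo-tet through a chair (exo attack would have to occur at the quaternary C7'), and the cyclopentane closes 5-exo-trig onto the carbonyl to give the trans-fused hydrindane. C7a' is set by SN2 inversion of the (3R) epoxide carbon and C7' is carried over from the epoxide with its hydroxyl equatorial; C3a' takes the equatorial acetyl orientation trans to the C7a' side chain; C3' is set when the tethered C2' carbon adds to the ketone held by trivalent samarium bridging the carbonyl oxygen and O7', which should place the new hydroxyl syn to O7' and the methyl pseudo-equatorial. The step needs C-alkylation at the epoxide to outrun O- and C-alkylation by the chloroethyl arm and attack by the ring A oxygen; the lithium counter-ion, the low temperature, the choice of chloride over bromide or iodide and the delocalised, weakly nucleophilic ring A enolate are meant to secure this.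

**Compound list**

1 | methyl 2,4,6-trihydroxybenzoate | COC(=O)c1c(O)cc(O)cc1O | starting material
2 | 3-methylbutanoyl chloride | CC(C)CC(Cl)=O | starting material
3 | methyl 2,4,6-trihydroxy-3-(3-methylbutanoyl)benzoate | COC(=O)c1c(O)cc(O)c(C(=O)CC(C)C)c1O | intermediate
4 | 1-bromo-3-methylbut-2-ene | CC(C)=CCBr | starting material
5 | methyl 2,4-dihydroxy-3-(3-methylbutanoyl)-5,5-bis(3-methylbut-2-en-1-yl)-6-oxocyclohexa-1,3-diene-1-carboxylate | COC(=O)C1=C(O)C(C(=O)CC(C)C)=C(O)C(CC=C(C)C)(CC=C(C)C)C1=O | intermediate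
6 | 5-hydroxy-4-(3-methylbutanoyl)-6,6-bis(3-methylbut-2-en-1-yl)cyclohex-4-ene-1,3-dione | CC(C)=CCC1(CC=C(C)C)C(=O)CC(=O)C(C(=O)CC(C)C)=C1O | intermediate
7 | 5-chloro-2-methylpent-2-ene | CC(C)=CCCCl | starting material
8 | (E)-5-chloro-2-methylpent-2-en-1-ol | OC/C(C)=C/CCCl | intermediate
9 | [(2R,3R)-3-(2-chloroethyl)-2-methyloxiran-2-yl]methanol | OC[C@@]1(C)O[C@@H]1CCCl | intermediate
10 | (2S,3R)-3-(2-chloroethyl)-2-methyloxirane-2-carbaldehyde | O=C[C@@]1(C)O[C@@H]1CCCl | intermediate
11 | 2-{[(2R,3R)-3-(2-chloroethyl)-2-methyloxiran-2-yl]methyl}-5-hydroxy-4-(3-methylbutanoyl)-6,6-bis(3-methylbut-2-en-1-yl)cyclohex-4-ene-1,3-dione (C2 epimers) | CC(C)=CCC1(CC=C(C)C)C(=O)C(C[C@@]2(C)O[C@@H]2CCCl)C(=O)C(C(=O)CC(C)C)=C1O | intermediate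
12 | but-3-en-2-one | CC(=O)C=C | starting material
13 | (1S)-1-{[(2R,3R)-3-(2-chloroethyl)-2-methyloxiran-2-yl]methyl}-4-hydroxy-3-(3-methylbutanoyl)-5,5-bis(3-methylbut-2-en-1-yl)-1-(3-oxobutyl)cyclohex-3-ene-2,6-dione | CC(C)=CCC1(CC=C(C)C)C(=O)[C@](CCC(C)=O)(C[C@@]2(C)O[C@@H]2CCCl)C(=O)C(C(=O)CC(C)C)=C1O | intermediate
14 | (6S,8S,9R,10R)-8-acetyl-9-(2-chloroethyl)-3,10-dihydroxy-10-methyl-2-(3-methylbutanoyl)-4,4-bis(3-methylbut-2-en-1-yl)spiro[5.5]undec-2-ene-1,5-dione | CC(C)=CCC1(CC=C(C)C)C(=O)[C@@]2(C[C@H](C(C)=O)[C@@H](CCCl)[C@](C)(O)C2)C(=O)C(C(=O)CC(C)C)=C1O | intermediate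
15 | (1S,3'R,3a'S,7'R,7a'R)-3',4,7'-trihydroxy-3',7'-dimethyl-3-(3-methylbutanoyl)-5,5-bis(3-methylbut-2-en-1-yl)-1',2',3',3a',4',6',7',7a'-octahydrospiro[cyclohex-3-ene-1,5'-indene]-2,6-dione | CC(C)=CCC1(CC=C(C)C)C(=O)[C@@]2(C[C@H]3[C@@H](CC[C@@]3(C)O)[C@](C)(O)C2)C(=O)C(C(=O)CC(C)C)=C1O | target

**Totals and risks**

Total step count: 9. Longest linear sequence: 6 steps (1, 2, 3, 7, 8, 9; the branch 4, 5, 6, 7, 8, 9 is equally long).

The three steps most likely to fail:

Step 9. The ketone enolate or the new C7' alkoxide may alkylate the chloroethyl arm before the reductive stage, or the photoreduction of the C–Cl bond may stay incomplete while the ketones are reduced instead. Fallback, from 13 to 15: the base stage alone is run and quenched cold with AcOH, and 14 is isolated. Chloride is exchanged for iodide (NaI, acetone, 50 °C) to give (6S,8S,9R,10R)-8-acetyl-3,10-dihydroxy-9-(2-iodoethyl)-10-methyl-2-(3-methylbutanoyl)-4,4-bis(3-methylbut-2-en-1-yl)spiro[5.5]undec-2-ene-1,5-dione F1. The cyclopentane is then closed by the dark SmI2–HMPA Barbier reaction in THF at −78 °C, which returns to 15.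

Step 7. The enolic oxygen of ring A may open the epoxide in an acid-promoted cyclisation during or after the reductive alkylation. Fallback, from 9 (with 6) back to 13: the epoxide is carried as its bromohydrin.
- Li2NiBr4 in THF should open 9 at the less hindered carbon to (2R,3S)-3-bromo-5-chloro-2-methylpentane-1,2-diol F2.
- TEMPO (cat.) with PhI(OAc)2 oxidises the primary alcohol to (2R,3S)-3-bromo-5-chloro-2-hydroxy-2-methylpentanal F3.
- Reductive alkylation of 6 as in step 7 gives 2-[(2R,3S)-3-bromo-5-chloro-2-hydroxy-2-methylpentyl]-5-hydroxy-4-(3-methylbutanoyl)-6,6-bis(3-methylbut-2-en-1-yl)cyclohex-4-ene-1,3-dione F4.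
- The Michael addition of step 8 gives (1S)-1-[(2R,3S)-3-bromo-5-chloro-2-hydroxy-2-methylpentyl]-4-hydroxy-3-(3-methylbutanoyl)-5,5-bis(3-methylbut-2-en-1-yl)-1-(3-oxobutyl)cyclohex-3-ene-2,6-dione F5.
- In step 9 one further equivalent of LiN(SiMe3)2 closes the epoxide with inversion, so that 13 forms in the flask and the route continues unchanged.

Step 8. Facial selectivity at C1 may be poor, either because the catalyst discriminates weakly between the two flanks of the trione enolate or because it is mismatched with the epoxide centres. Fallback, from 11 to 13: the Michael addition is run without chiral control (Et3N cat., MeCN) to give 13 together with its epimer (1R)-1-{[(2R,3R)-3-(2-chloroethyl)-2-methyloxiran-2-yl]methyl}-4-hydroxy-3-(3-methylbutanoyl)-5,5-bis(3-methylbut-2-en-1-yl)-1-(3-oxobutyl)cyclohex-3-ene-2,6-dione F6. The two are separated by chromatography, and F6 is returned to 11 by base-induced retro-Michael cleavage (KOtBu cat., toluene, reduced pressure to strip the enone) and resubmitted.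

Further compounds
F1 | step 9 | (6S,8S,9R,10R)-8-acetyl-3,10-dihydroxy-9-(2-iodoethyl)-10-methyl-2-(3-methylbutanoyl)-4,4-bis(3-methylbut-2-en-1-yl)spiro[5.5]undec-2-ene-1,5-dione | CC(C)=CCC1(CC=C(C)C)C(=O)[C@@]2(C[C@H](C(C)=O)[C@@H](CCI)[C@](C)(O)C2)C(=O)C(C(=O)CC(C)C)=C1O
F2 | step 7 | (2R,3S)-3-bromo-5-chloro-2-methylpentane-1,2-diol | OC[C@@](C)(O)[C@@H](Br)CCCl
F3 | step 7 | (2R,3S)-3-bromo-5-chloro-2-hydroxy-2-methylpentanal | O=C[C@@](C)(O)[C@@H](Br)CCCl
F4 | step 7 | 2-[(2R,3S)-3-bromo-5-chloro-2-hydroxy-2-methylpentyl]-5-hydroxy-4-(3-methylbutanoyl)-6,6-bis(3-methylbut-2-en-1-yl)cyclohex-4-ene-1,3-dione | CC(C)=CCC1(CC=C(C)C)C(=O)C(C[C@@](C)(O)[C@@H](Br)CCCl)C(=O)C(C(=O)CC(C)C)=C1O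
F5 | step 7 | (1S)-1-[(2R,3S)-3-bromo-5-chloro-2-hydroxy-2-methylpentyl]-4-hydroxy-3-(3-methylbutanoyl)-5,5-bis(3-methylbut-2-en-1-yl)-1-(3-oxobutyl)cyclohex-3-ene-2,6-dione | CC(C)=CCC1(CC=C(C)C)C(=O)[C@](CCC(C)=O)(C[C@@](C)(O)[C@@H](Br)CCCl)C(=O)C(C(=O)CC(C)C)=C1O
F6 | step 8 | (1R)-1-{[(2R,3R)-3-(2-chloroethyl)-2-methyloxiran-2-yl]methyl}-4-hydroxy-3-(3-methylbutanoyl)-5,5-bis(3-methylbut-2-en-1-yl)-1-(3-oxobutyl)cyclohex-3-ene-2,6-dione | CC(C)=CCC1(CC=C(C)C)C(=O)[C@@](CCC(C)=O)(C[C@@]2(C)O[C@@H]2CCCl)C(=O)C(C(=O)CC(C)C)=C1O
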